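The 20-membered lactam ring is opened at the bond between the cinnamamide nitrogen (spermidine N1) and the adjacent CH2 of the three-carbon arm. The key step is an intramolecular Mitsunobu N-alkylation: the aryl-side (Z)-cinnamamide, activated as its N-Boc acyl carbamate, is the only N–H acidic enough to be alkylated by the activated primary alcohol, so one operation closes the macrocycle and completes the spermidine chain with both (Z)-alkenes and both stereocentres already in place. The precursor is a seco hydroxy acyl carbamate hung on the cis-fused hexahydrodibenzofuran core, whose C9b/C4a stereocentres come from an enantioselective deprotonation of a 4-aryl-4-cyanocyclohexanone and an oxa-Michael closure.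

Key step: step 15

Assumption: the sense of induction of the chiral lithium amide in step 3 is taken by analogy with 4-tert-butylcyclohexanone (aryl as the equatorial anchor); it is to be checked on the crystalline bromo keto nitrile from step 5 (anomalous dispersion of Br), and the (S,S)-amide is used instead if the sense is opposite.

Step 1
Reactants: 1 2-(5-bromo-2-methoxyphenyl)acetonitrile; 2 methyl acrylate (2.2 equiv)
Product: 4 methyl 5-(5-bromo-2-methoxyphenyl)-5-cyano-2-oxocyclohexane-1-carboxylate, via pimelate diester 3 (not isolated)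
Conditions: KOt-Bu (2.5 equiv), THF, 0 °C to rt; aq. HCl quench
Reagents that add atoms: none
Why: Two Michael additions of the benzylic nitrile anion to methyl acrylate followed by Dieckmann condensation of the resulting pimelate build the six-membered ring around the future C9b; the product is racemic and its stereocentres are erased in step 2.

Step 2
Reactants: 4 methyl 5-(5-bromo-2-methoxyphenyl)-5-cyano-2-oxocyclohexane-1-carboxylate
Product: 5 1-(5-bromo-2-methoxyphenyl)-4-oxocyclohexane-1-carbonitrile
Conditions: AcOH, 10% aq. H2SO4, 100 °C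
Reagents that add atoms: none
Why: Acid hydrolysis and decarboxylation of the β-keto ester should give the achiral, mirror-symmetric ketone, the hindered tertiary nitrile and the aryl methyl ether being inert here.

Step 3
Reactants: 5 1-(5-bromo-2-methoxyphenyl)-4-oxocyclohexane-1-carbonitrile
Product: 6 (1R)-1-(5-bromo-2-methoxyphenyl)-4-[(trimethylsilyl)oxy]cyclohex-3-ene-1-carbonitrile
Conditions: (R,R)-bis(1-phenylethyl)amine hydrochloride, n-BuLi (2 equiv), THF, −78 °C; Me3SiCl (5 equiv), then 5, −100 °C
Reagents that add atoms: chlorotrimethylsilane, C[Si](C)(C)Cl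
Why: Enantioselective deprotonation with a chiral lithium amide under internal Me3SiCl quench (chiral-base desymmetrisation) distinguishes the two enantiotopic α-methylene groups of the conformationally biased ketone (aryl equatorial), so the quaternary carbon becomes the (R)-stereocentre that will be C9b.

Step 4
Reactants: 6 (1R)-1-(5-bromo-2-methoxyphenyl)-4-[(trimethylsilyl)oxy]cyclohex-3-ene-1-carbonitrile
Product: 7 (1R)-1-(5-bromo-2-methoxyphenyl)-4-oxocyclohex-2-ene-1-carbonitrile
Conditions: Pd(OAc)2 (1.05 equiv), MeCN, rt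
Reagents that add atoms: none
Why: Saegusa–Ito oxidation should convert the silyl enol ether regiospecifically into the enone on the side fixed in step 3; the quaternary stereocentre cannot epimerise and the aryl bromide is untouched by ligand-free palladium at rt.

Step 5
Reactants: 7 (1R)-1-(5-bromo-2-methoxyphenyl)-4-oxocyclohex-2-ene-1-carbonitrile
Product: 9 (4aR,9bR)-8-bromo-3-oxo-1,2,3,4,4a,9b-hexahydrodibenzo[b,d]furan-9b-carbonitrile, via phenol enone 8 (not isolated)
Conditions: BBr3 (3 equiv), CH2Cl2, −78 to 0 °C; then MeOH, sat. aq. NaHCO3, rt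
Reagents that add atoms: none
Why: BBr3 cleaves the aryl methyl ether and the freed ortho-phenol adds to the enone β-carbon in a 5-exo-trig intramolecular oxa-Michael reaction that can only give the cis-fused dihydrobenzofuran, so C9b dictates the new C4a stereocentre.

Step 6
Reactants: 9 (4aR,9bR)-8-bromo-3-oxo-1,2,3,4,4a,9b-hexahydrodibenzo[b,d]furan-9b-carbonitrile
Product: 10 (4a'R,9b'R)-8'-bromo-1',2',4',4a'-tetrahydro-9b'H-spiro[[1,3]dioxolane-2,3'-dibenzo[b,d]furan]-9b'-carbonitrile
Conditions: ethylene glycol, p-TsOH·H2O (cat.), benzene, reflux, Dean–Stark trap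
Reagents that add atoms: ethylene glycol, OCCO
Why: Acid-catalysed ketalisation with azeotropic removal of water masks the ketone against the hydride, the strong bases and the coupling conditions of the later steps.

Step 7
Reactants: 10 (4a'R,9b'R)-8'-bromo-1',2',4',4a'-tetrahydro-9b'H-spiro[[1,3]dioxolane-2,3'-dibenzo[b,d]furan]-9b'-carbonitrile
Product: 11 (4a'R,9b'S)-8'-bromo-1',2',4',4a'-tetrahydro-9b'H-spiro[[1,3]dioxolane-2,3'-dibenzo[b,d]furan]-9b'-carbaldehyde
Conditions: i-Bu2AlH (1.5 equiv), toluene, −78 °C; then aq. KNaC4H4O6 (potassium sodium tartrate), rt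
Reagents that add atoms: water, O
Why: i-Bu2AlH adds once to the nitrile (partial nitrile reduction) to give an aluminium imine that is hydrolysed on work-up to the non-enolisable neopentyl aldehyde; aryl bromide and ketal are inert.

Step 8
Reactants: 11 (4a'R,9b'S)-8'-bromo-1',2',4',4a'-tetrahydro-9b'H-spiro[[1,3]dioxolane-2,3'-dibenzo[b,d]furan]-9b'-carbaldehyde; 12 methyl bis(2,2,2-trifluoroethyl)phosphonoacetate
Product: 13 methyl (2Z)-3-[(4a'R,9b'S)-8'-bromo-1',2',4',4a'-tetrahydro-9b'H-spiro[[1,3]dioxolane-2,3'-dibenzo[b,d]furan]-9b'-yl]prop-2-enoate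
Conditions: KN(SiMe3)2, 18-crown-6, THF, −78 °C
Reagents that add atoms: none
Why: Still–Gennari olefination: the electron-poor trifluoroethyl phosphonate eliminates under kinetic control and should give the (Z)-enoate even on this hindered, non-enolisable aldehyde.

Step 9
Reactants: 13 methyl (2Z)-3-[(4a'R,9b'S)-8'-bromo-1',2',4',4a'-tetrahydro-9b'H-spiro[[1,3]dioxolane-2,3'-dibenzo[b,d]furan]-9b'-yl]prop-2-enoate
Product: 14 (2Z)-3-[(4a'R,9b'S)-8'-bromo-1',2',4',4a'-tetrahydro-9b'H-spiro[[1,3]dioxolane-2,3'-dibenzo[b,d]furan]-9b'-yl]prop-2-enoic acid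
Conditions: LiOH·H2O, THF–MeOH–H2O, rt; then 1 M HCl to pH 4 at 0 °C
Reagents that add atoms: lithium hydroxide (hydroxide oxygen), [Li+].[OH-]
Why: Mild saponification of the methyl ester (ester hydrolysis) should leave the (Z)-alkene, the ketal and the aryl bromide unchanged.

Step 10
Reactants: 15 3-aminopropan-1-ol (3 equiv); 16 4-bromobutanenitrile
Product: 18 tert-butyl (3-cyanopropyl)(3-hydroxypropyl)carbamate, via amino nitrile 17 (not isolated)
Conditions: K2CO3, MeCN, 60 °C; then Boc2O, rt
Reagents that add atoms: di-tert-butyl dicarbonate, CC(C)(C)OC(=O)OC(=O)OC(C)(C)C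
Why: SN2 alkylation of the amine used in excess gives the secondary amine, which Boc2O acylates at nitrogen in preference to the hydroxyl group (carbamate formation); Boc-protected excess amine is removed by chromatography.

Step 11
Reactants: 18 tert-butyl (3-cyanopropyl)(3-hydroxypropyl)carbamate
Product: 19 tert-butyl (4-aminobutyl)(3-hydroxypropyl)carbamate
Conditions: H2 (5 bar), Raney Ni, 7 M NH3 in MeOH, rt
Reagents that add atoms: none
Why: Catalytic hydrogenation of the nitrile gives the primary amine, ammonia suppressing secondary-amine formation; carbamate and alcohol are inert.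

Step 12
Reactants: 14 (2Z)-3-[(4a'R,9b'S)-8'-bromo-1',2',4',4a'-tetrahydro-9b'H-spiro[[1,3]dioxolane-2,3'-dibenzo[b,d]furan]-9b'-yl]prop-2-enoic acid; 19 tert-butyl (4-aminobutyl)(3-hydroxypropyl)carbamate
Product: 20 tert-butyl N-{4-[(2Z)-3-[(4a'R,9b'S)-8'-bromo-1',2',4',4a'-tetrahydro-9b'H-spiro[[1,3]dioxolane-2,3'-dibenzo[b,d]furan]-9b'-yl]prop-2-enamido]butyl}-N-(3-hydroxypropyl)carbamate
Conditions: EDC·HCl, HOBt, i-Pr2NEt, CH2Cl2, 0 °C to rt
Reagents that add atoms: none
Why: Carbodiimide-mediated amide coupling acylates the primary amine chemoselectively in the presence of the primary alcohol and should keep the (Z)-geometry.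

Step 13
Reactants: 21 (2Z)-3-iodoprop-2-enoic acid; 22 tert-butyl carbamate (2 equiv)
Product: 24 tert-butyl N-[(2Z)-3-iodoprop-2-enoyl]carbamate, via acid chloride 23 (not isolated)
Conditions: (COCl)2, DMF (cat.), CH2Cl2, 0 °C, then evaporation; 22, LiN(SiMe3)2 (2 equiv), THF, −78 °C
Reagents that add atoms: none
Why: N-Acylation of lithiated tert-butyl carbamate by the acid chloride gives the acyl carbamate with its imide-type N–H; the low temperature should keep the (Z)-iodoalkene intact.

Step 14
Reactants: 20 tert-butyl N-{4-[(2Z)-3-[(4a'R,9b'S)-8'-bromo-1',2',4',4a'-tetrahydro-9b'H-spiro[[1,3]dioxolane-2,3'-dibenzo[b,d]furan]-9b'-yl]prop-2-enamido]butyl}-N-(3-hydroxypropyl)carbamate; 24 tert-butyl N-[(2Z)-3-iodoprop-2-enoyl]carbamate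
Product: 26 tert-butyl N-[(2Z)-3-[(4a'R,9b'S)-9b'-[(1Z)-3-({4-[(tert-butoxycarbonyl)(3-hydroxypropyl)amino]butyl}amino)-3-oxoprop-1-en-1-yl]-1',2',4',4a'-tetrahydro-9b'H-spiro[[1,3]dioxolane-2,3'-dibenzo[b,d]furan]-8'-yl]prop-2-enoyl]carbamate, via pinacol boronate 25 (not isolated)
Conditions: B2pin2, Pd(dppf)Cl2 (5 mol %), KOAc, 1,4-dioxane, 85 °C; then 24, aq. K3PO4, 50 °C
Reagents that add atoms: none
Why: Miyaura borylation of the aryl bromide followed in the same pot by Suzuki–Miyaura coupling with the (Z)-vinyl iodide, which proceeds with retention of alkene geometry, installs the (Z)-cinnamoyl carbamate; the deprotonated acyl carbamate resists hydrolysis.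

Step 15
Reactants: 26 tert-butyl N-[(2Z)-3-[(4a'R,9b'S)-9b'-[(1Z)-3-({4-[(tert-butoxycarbonyl)(3-hydroxypropyl)amino]butyl}amino)-3-oxoprop-1-en-1-yl]-1',2',4',4a'-tetrahydro-9b'H-spiro[[1,3]dioxolane-2,3'-dibenzo[b,d]furan]-8'-yl]prop-2-enoyl]carbamate
Product: 27 bis-Boc macrocyclic ketal (the target with its C3 ketone as ethylene ketal and with Boc on the cinnamamide nitrogen and on the amine nitrogen)
Conditions: PPh3 (3 equiv), DIAD (3 equiv), THF–toluene, 0.002 M, syringe-pump addition of 26, 0 °C to rt
Reagents that add atoms: none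
Why: PPh3 and DIAD form the betaine, which deprotonates the acyl carbamate N–H of 26 and turns the primary hydroxyl into an alkoxyphosphonium ion that the imide-type nitrogen displaces by SN2 attack at the terminal CH2 of the three-carbon arm. The closest known reaction type is the Mitsunobu N-alkylation of imide-type N–H acids (di-tert-butyl iminodicarbonate, phthalimide, sulfonamides) and its macrocyclising Fukuyama–Mitsunobu variant used for polyamine lactams. The 20-membered ring is closed in the exo-tet mode (20-exo-tet) at an unhindered primary carbon; no stereocentre is created, and C4a, C9b and both (Z)-alkenes are not engaged because the medium is essentially neutral. The step needs nitrogen selectivity among three N–H or N-acyl sites, N- over O-alkylation, and ring closure over oligomerisation: only the acyl carbamate falls in the Mitsunobu acidity window (the secondary acrylamide N–H does not), its delocalised anion alkylates at nitrogen, and high dilution with slow addition favours the intramolecular path, helped by the two (Z)-enamide turns on the rigid cis-fused core. The ethylene ketal keeps the β-aryloxy ketone out of play.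

Step 16
Reactants: 27 bis-Boc macrocyclic ketal
Product: 28 CNP0415009.2
Conditions: TFA–H2O (9:1), 0 °C to rt; then aq. NaHCO3
Reagents that add atoms: water, O
Why: One global acidolysis removes both Boc groups (loss of the tert-butyl cation, then decarboxylation) and hydrolyses the dioxolane; the cis ring fusion is the only accessible one, so reversible retro-oxa-Michael chemistry cannot scramble C4a.

Compound list
1 | 2-(5-bromo-2-methoxyphenyl)acetonitrile | COc1ccc(Br)cc1CC#N | starting material
2 | methyl acrylate | C=CC(=O)OC | starting material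
3 | dimethyl 4-(5-bromo-2-methoxyphenyl)-4-cyanoheptanedioate | COC(=O)CCC(C#N)(CCC(=O)OC)c1cc(Br)ccc1OC | intermediate (not isolated)
4 | methyl 5-(5-bromo-2-methoxyphenyl)-5-cyano-2-oxocyclohexane-1-carboxylate (racemic; keto/enol and diastereomer mixture) | COC(=O)C1CC(C#N)(c2cc(Br)ccc2OC)CCC1=O | intermediate
5 | 1-(5-bromo-2-methoxyphenyl)-4-oxocyclohexane-1-carbonitrile | N#CC1(c2cc(Br)ccc2OC)CCC(=O)CC1 | intermediate
6 | (1R)-1-(5-bromo-2-methoxyphenyl)-4-[(trimethylsilyl)oxy]cyclohex-3-ene-1-carbonitrile | C[Si](C)(C)OC1=CC[C@@](C#N)(c2cc(Br)ccc2OC)CC1 | intermediate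
7 | (1R)-1-(5-bromo-2-methoxyphenyl)-4-oxocyclohex-2-ene-1-carbonitrile | O=C1CC[C@](c2cc(Br)ccc2OC)(C=C1)C#N | intermediate
8 | (1R)-1-(5-bromo-2-hydroxyphenyl)-4-oxocyclohex-2-ene-1-carbonitrile | O=C1CC[C@](c2cc(Br)ccc2O)(C=C1)C#N | intermediate (not isolated)
9 | (4aR,9bR)-8-bromo-3-oxo-1,2,3,4,4a,9b-hexahydrodibenzo[b,d]furan-9b-carbonitrile (cis-fused) | O=C1CC[C@]2(C#N)c3cc(Br)ccc3O[C@@H]2C1 | intermediate
10 | (4a'R,9b'R)-8'-bromo-1',2',4',4a'-tetrahydro-9b'H-spiro[[1,3]dioxolane-2,3'-dibenzo[b,d]furan]-9b'-carbonitrile | O1CCOC12CC[C@]3(C#N)c4cc(Br)ccc4O[C@@H]3C2 | intermediate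
11 | (4a'R,9b'S)-8'-bromo-1',2',4',4a'-tetrahydro-9b'H-spiro[[1,3]dioxolane-2,3'-dibenzo[b,d]furan]-9b'-carbaldehyde | O1CCOC12CC[C@]3(C=O)c4cc(Br)ccc4O[C@@H]3C2 | intermediate
12 | methyl bis(2,2,2-trifluoroethyl)phosphonoacetate | COC(=O)CP(=O)(OCC(F)(F)F)OCC(F)(F)F | starting material
13 | methyl (2Z)-3-[(4a'R,9b'S)-8'-bromo-1',2',4',4a'-tetrahydro-9b'H-spiro[[1,3]dioxolane-2,3'-dibenzo[b,d]furan]-9b'-yl]prop-2-enoate | O1CCOC12CC[C@]3(/C=C\C(=O)OC)c4cc(Br)ccc4O[C@@H]3C2 | intermediate
14 | (2Z)-3-[(4a'R,9b'S)-8'-bromo-1',2',4',4a'-tetrahydro-9b'H-spiro[[1,3]dioxolane-2,3'-dibenzo[b,d]furan]-9b'-yl]prop-2-enoic acid | O1CCOC12CC[C@]3(/C=C\C(O)=O)c4cc(Br)ccc4O[C@@H]3C2 | intermediate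
15 | 3-aminopropan-1-ol | NCCCO | starting material
16 | 4-bromobutanenitrile | N#CCCCBr | starting material
17 | 4-[(3-hydroxypropyl)amino]butanenitrile | N#CCCCNCCCO | intermediate (not isolated)
18 | tert-butyl (3-cyanopropyl)(3-hydroxypropyl)carbamate | N#CCCCN(CCCO)C(=O)OC(C)(C)C | intermediate
19 | tert-butyl (4-aminobutyl)(3-hydroxypropyl)carbamate | NCCCCN(CCCO)C(=O)OC(C)(C)C | intermediate
20 | tert-butyl N-{4-[(2Z)-3-[(4a'R,9b'S)-8'-bromo-1',2',4',4a'-tetrahydro-9b'H-spiro[[1,3]dioxolane-2,3'-dibenzo[b,d]furan]-9b'-yl]prop-2-enamido]butyl}-N-(3-hydroxypropyl)carbamate | O1CCOC12CC[C@]3(/C=C\C(=O)NCCCCN(CCCO)C(=O)OC(C)(C)C)c4cc(Br)ccc4O[C@@H]3C2 | intermediate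
21 | (2Z)-3-iodoprop-2-enoic acid | OC(=O)/C=C\I | starting material
22 | tert-butyl carbamate | NC(=O)OC(C)(C)C | starting material
23 | (2Z)-3-iodoprop-2-enoyl chloride | ClC(=O)/C=C\I | intermediate (not isolated)
24 | tert-butyl N-[(2Z)-3-iodoprop-2-enoyl]carbamate | O=C(/C=C\I)NC(=O)OC(C)(C)C | intermediate
25 | pinacol boronate of 20 (Bpin in place of Br at C8') | O1CCOC12CC[C@]3(/C=C\C(=O)NCCCCN(CCCO)C(=O)OC(C)(C)C)c4cc(B5OC(C)(C)C(C)(C)O5)ccc4O[C@@H]3C2 | intermediate (not isolated)
26 | tert-butyl N-[(2Z)-3-[(4a'R,9b'S)-9b'-[(1Z)-3-({4-[(tert-butoxycarbonyl)(3-hydroxypropyl)amino]butyl}amino)-3-oxoprop-1-en-1-yl]-1',2',4',4a'-tetrahydro-9b'H-spiro[[1,3]dioxolane-2,3'-dibenzo[b,d]furan]-8'-yl]prop-2-enoyl]carbamate | O1CCOC12CC[C@]3(/C=C\C(=O)NCCCCN(CCCO)C(=O)OC(C)(C)C)c4cc(/C=C\C(=O)NC(=O)OC(C)(C)C)ccc4O[C@@H]3C2 | intermediate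
27 | bis-Boc macrocyclic ketal: 20-membered (Z,Z)-bis-enamide macrocycle, (4aR,9bS) in dibenzofuran numbering, C3 ketone as ethylene ketal, Boc on spermidine N1 (cinnamamide N) and N4 (amine N) | C15(OCCO5)CC[C@]23/C=C\C(=O)NCCCCN(C(=O)OC(C)(C)C)CCCN(C(=O)OC(C)(C)C)C(=O)/C=C\c4ccc(c2c4)O[C@@H]3C1 | intermediate
28 | CNP0415009.2: 20-membered macrocycle in which spermidine N8 is acylated by the (Z)-acrylic acid on C9b and N1 by the (Z)-acrylic acid on C8 of cis-(4aR,9bS)-1,2,4,4a-tetrahydrodibenzo[b,d]furan-3(9bH)-one | O=C1CC[C@]23/C=C\C(=O)NCCCCNCCCNC(=O)/C=C\c4ccc(c2c4)O[C@@H]3C1 | target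

Total step count: 16. Longest linear sequence: 13 steps (steps 1 to 9, 12, 14, 15, 16).

Steps most likely to fail

Step 15 (macrocyclisation). Oligomerisation may outrun ring closure; the carbonyl oxygen of the N-Boc group on the chain may attack the activated carbon and form a six-membered cyclic carbamate with loss of the tert-butyl group; the acyl carbamate may alkylate on oxygen; and free phosphine may isomerise the activated (Z)-cinnamoyl unit by reversible conjugate addition. The fallback replaces the redox condensation by a discrete alkyl halide and an anionic alkylation without phosphine in the ring-closing event. It sets out from 26, whose primary alcohol is converted with I2, PPh3 and imidazole in CH2Cl2 at 0 °C into the primary iodide F1. F1 is then added slowly to Cs2CO3 in DMF at 0.002 M and 40 °C, where the caesium salt of the acyl carbamate should close the same N–CH2 bond. The route is rejoined at 27.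

Step 3 (enantioselective deprotonation). Discrimination of the enantiotopic α-protons may be insufficient, or the sense of induction may be the wrong one for the ortho-substituted aryl nitrile. The fallback changes from a chiral base to a biocatalytic desymmetrisation and sets out from 5. Oxidation with 2-iodoxybenzoic acid (3 equiv) in DMSO at 80 °C should give the achiral cyclohexadienone F2. An ene-reductase of the Old Yellow Enzyme family, chosen from a panel for the (R)-product, with NADP+, glucose dehydrogenase and D-glucose in phosphate buffer pH 7 with DMSO cosolvent, would then reduce one of the two enantiotopic C=C bonds. This rejoins the route at 7 and saves the silyl enol ether stage. In either variant the enantiomeric purity should be upgradable by recrystallisation of 9.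

Step 14 (borylation and Suzuki–Miyaura coupling). Protodeboronation, partial Z-to-E isomerisation on palladium, or degradation of the iodoacryloyl carbamate in aqueous base may erode the coupling. The fallback builds the alkene by a Heck reaction and sets its geometry afterwards. Acryloyl chloride and lithiated tert-butyl carbamate (as in step 13) give tert-butyl acryloylcarbamate F3. Setting out from 20, Heck coupling with F3 (Pd(OAc)2, P(o-tol)3, Et3N, DMF, 90 °C) should give the (E)-cinnamoyl carbamate F4. Triplet-sensitised E-to-Z isomerisation (Ir(ppy)3 1 mol %, blue LEDs, MeCN, rt) then acts only on the styrene-type alkene, because the alkyl-substituted (Z)-acrylamide lies too high in triplet energy. The route is rejoined at 26.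

Further compounds
F1 | step 15 | iodide of 26 (I in place of the primary OH) | O1CCOC12CC[C@]3(/C=C\C(=O)NCCCCN(CCCI)C(=O)OC(C)(C)C)c4cc(/C=C\C(=O)NC(=O)OC(C)(C)C)ccc4O[C@@H]3C2
F2 | step 3 | 1-(5-bromo-2-methoxyphenyl)-4-oxocyclohexa-2,5-diene-1-carbonitrile | N#CC1(c2cc(Br)ccc2OC)C=CC(=O)C=C1
F3 | step 14 | tert-butyl acryloylcarbamate | C=CC(=O)NC(=O)OC(C)(C)C
F4 | step 14 | (E)-cinnamoyl isomer of 26 | O1CCOC12CC[C@]3(/C=C\C(=O)NCCCCN(CCCO)C(=O)OC(C)(C)C)c4cc(/C=C/C(=O)NC(=O)OC(C)(C)C)ccc4O[C@@H]3C2
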